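**Plan**

- **Numbering:** the skeleton is tetracyclo[6.4.0.0(2,7).0(3,6)]dodecane. Ring A is the cyclohexane C1/C8–C12 with the chain on C10, ring B is C1-C2-C7-C8, ring C is C2-C3-C6-C7 (central cyclobutane), and ring D is C3-C4-C5-C6.
- **Enabling feature:** rings B, C and D share one eight-carbon perimeter C1–C8, crossed only by the rungs C2–C7 and C3–C6, and both rungs are edges of ring C. Without the rungs the perimeter is a cyclooctane. At the triene level (C2=C3, C4=C5, C6=C7) a 6π and then a 4π electrocyclisation redraw exactly these rungs, a pericyclic copy of the presumed biosynthetic rung-by-rung zipping of a folded polyene chain.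
- **Retrosynthetic cuts, in order:** the benzylidene acetal and C10–C1' (as C=C, Wittig); C10=O back to the meso alkene C10=C11; rung C3–C6, then rung C2–C7; finally C8–C9 and C1–C12 (double alkylation of the C8H8 dianion).
- **Forward order:** ring A is annulated onto cyclooctatetraene and ring B closes thermally. Rings C and D close in the last ring-forming event, and ring C is complete only then. The ether-linked C8 chain is made separately and joined afterwards.
- **Stereochemistry:** C1/C8 become cis in the tethered alkylation. C2/C7 and C3/C6 become cis through the two disrotations and anti through exo preferences, all in a meso series. The absolute configuration comes from a desymmetrising hydroboration with (+)-Ipc2BH, and C10 is set by hydrogen delivery to the convex face.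

Key step: step 2

Assumption: the sense of induction in step 4 is extrapolated from simple cis-alkenes, since (+)-Ipc2BH, made from (−)-α-pinene, converts (Z)-but-2-ene into (S)-butan-2-ol. If the meso alkene responds in the opposite sense, (−)-Ipc2BH is used and nothing else changes.

**Step 1**
Reactants: 1 cycloocta-1,3,5,7-tetraene; 2 (Z)-1,4-dichlorobut-2-ene
Product: 4 cis-bicyclo[6.4.0]dodeca-2,4,6,10-tetraene (meso; H-1/H-8 cis; all alkenes Z), via dipotassium cyclooctatetraenide 3 (not isolated)
Conditions: K (2.1 equiv), THF, 0 °C to rt; this solution added slowly to 2, THF, −78 °C to 0 °C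
Reagents that add atoms: none
Why: Double SN2 alkylation of the ten-π-electron dianion by an α,ω-dihalide is the established annulation route to bicyclo[6.n.0]trienes; the first substitution leaves a cyclooctatrienyl anion whose neighbouring carbon closes ring A (6-exo-tet) on the face that carries the tether, so that C1 and C8 should emerge cis, and chloride leaving groups with inverse addition in the cold hold back electron transfer.

**Step 2**
Reactants: 4 cis-bicyclo[6.4.0]dodeca-2,4,6,10-tetraene
Product: 6 tetracyclo[6.4.0.0(2,7).0(3,6)]dodeca-4,10-diene (meso; all three fusions cis; neighbouring rings anti), via tricyclic triene 5 (not isolated)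
Conditions: degassed pentane (dilute), 50 °C, dark; then hν (300 nm lamps, Pyrex), −10 °C; warm/irradiate cycles repeated
Reagents that add atoms: none
Why: Warming lets the all-Z triene C2=C3–C4=C5–C6=C7 of 4 close thermally by a disrotatory 6π electrocyclisation (new bond C2–C7) to the cyclohexa-1,3-diene 5, and excitation of that diene closes it by a disrotatory 4π electrocyclisation (new bond C3–C6) to 6, which no longer absorbs and should therefore accumulate. The closest known reaction types are the cycloocta-1,3,5-triene/bicyclo[4.2.0]octa-2,4-diene valence tautomerism and the photochemical closure of cis-5,6-ring-fused cyclohexa-1,3-dienes to bicyclo[2.2.0]hex-2-enes, a class that includes the bicyclo[4.2.0]octa-2,4-dienes formed as arene–alkene ortho photoadducts. Ring B is closed transannularly by the 6π step, rings C and D are both closed by the single bond C3–C6 of the 4π step, and ring C, the only ring that holds both new bonds, is thus the last ring of the skeleton to be completed. C2 and C7 become cis because disrotation of a Z,Z,Z-triene puts both hydrogens on one face, and they should lie anti to H-1/H-8 because the closure is reversible and the tautomer with ring A on the exo side is the less crowded one; C3 and C6 become cis by the second disrotation, which should turn C4=C5 away from ring B because the syn fold presses ring D against ring B. The step needs chromophore and site selectivity: the isolated alkene C10=C11 does not absorb at 300 nm and is held far from the diene in anti-5, long-wavelength light favours the flatter diene of 5 over the twisted triene of 4, and unchanged 4 is fed back through the warm/irradiate cycles. The temperature stays at or below 50 °C so that hydrogen shifts in 4 and an intramolecular Diels–Alder reaction of the minor syn tautomer remain slow.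

**Step 3**
Reactants: 6 tetracyclo[6.4.0.0(2,7).0(3,6)]dodeca-4,10-diene
Product: 7 tetracyclo[6.4.0.0(2,7).0(3,6)]dodec-10-ene (meso)
Conditions: KO2CN=NCO2K (1.5 equiv), AcOH, MeOH, 0 °C
Reagents that add atoms: none
Why: Concerted syn hydrogen transfer from diimide is driven by strain relief, so the cyclobutene C4=C5 of ring D should be saturated well before the unstrained cyclohexene C10=C11; no stereocentre is formed and no metal that could insert into the strained σ-bonds is present.

**Step 4**
Reactants: 7 tetracyclo[6.4.0.0(2,7).0(3,6)]dodec-10-ene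
Product: 9 (1R,2S,3S,6R,7R,8S,10R)-tetracyclo[6.4.0.0(2,7).0(3,6)]dodecan-10-ol (OH on the face of H-1/H-8), via trialkylborane 8 (not isolated)
Conditions: pre-formed crystalline (+)-Ipc2BH, THF, −25 °C to 0 °C; then NaOH, H2O2, 0 °C to rt
Reagents that add atoms: hydrogen peroxide (OO)
Why: Reagent-controlled asymmetric hydroboration–oxidation desymmetrises the meso cis-alkene: boron should add to the convex face (that of H-1/H-8), the reagent should select C10 over its enantiotopic partner C11, oxidation proceeds with retention, and any alcohol from concave-face attack is a diastereomer that chromatography removes, which protects the enantiomeric purity of the next compound.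

**Step 5**
Reactants: 9 (10R)-tetracyclododecan-10-ol
Product: 10 (1R,2S,3S,6R,7R,8S)-tetracyclo[6.4.0.0(2,7).0(3,6)]dodecan-10-one
Conditions: Dess–Martin periodinane, NaHCO3, CH2Cl2, 0 °C to rt
Reagents that add atoms: none
Why: Dess–Martin oxidation is neutral and mild toward the strained core; the carbinol centre is erased on purpose, the position of the carbonyl (β to C8, γ to C1) now carries the absolute information, and both α-carbons are CH2 groups, so nothing can epimerise.

**Step 6**
Reactants: 11 cis-2-phenyl-1,3-dioxan-5-ol (1,3-O-benzylideneglycerol); 12 1,8-dibromooctane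
Product: 14 cis-5-(8-bromooctyloxy)-2-phenyl-1,3-dioxane, via sodium alkoxide 13 (not isolated)
Conditions: NaH, DMF, 0 °C; then 12 (4 equiv), rt
Reagents that add atoms: none
Why: Williamson ether synthesis at the only free hydroxyl of the glycerol acetal is the standard way to 2-O-alkylglycerols, and the excess of dibromide suppresses double substitution.

**Step 7**
Reactants: 14 cis-5-(8-bromooctyloxy)-2-phenyl-1,3-dioxane
Product: 15 [8-(cis-2-phenyl-1,3-dioxan-5-yloxy)octyl]triphenylphosphonium bromide
Conditions: PPh3, MeCN, reflux
Reagents that add atoms: triphenylphosphine (c1ccccc1P(c1ccccc1)c1ccccc1)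
Why: SN2 quaternisation of a primary bromide by the phosphine is routine, and the acetal is inert under these neutral conditions.

**Step 8**
Reactants: 15 phosphonium bromide; 10 tetracyclododecan-10-one
Product: 17 cis-5-[8-((1R,2S,3S,6R,7R,8S)-tetracyclo[6.4.0.0(2,7).0(3,6)]dodecan-10-ylidene)octyloxy]-2-phenyl-1,3-dioxane (E/Z mixture), via phosphonium ylide 16 (not isolated)
Conditions: NaN(SiMe3)2, THF, 0 °C; then 10, −78 °C to rt
Reagents that add atoms: none
Why: Wittig olefination of an unhindered cyclohexanone by a non-stabilised ylide joins the chain at C10; the alkene geometry is irrelevant because both isomers converge in the next step.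

**Step 9**
Reactants: 17 alkylidene acetal
Product: 19 2-{8-[(1R,2S,3S,6R,7R,8S,10S)-tetracyclo[6.4.0.0(2,7).0(3,6)]dodecan-10-yl]octyloxy}propane-1,3-diol (target), via saturated acetal 18 (not isolated)
Conditions: H2 (1 atm), Pd/C, EtOAc–EtOH, rt
Reagents that add atoms: none
Why: In this heterogeneous hydrogenation and hydrogenolysis the alkene should adsorb through the convex face of ring A, because the axial C8–C7 bond and the ladder behind it screen the other face in the favoured conformer, so H-10 arrives syn to H-1/H-8 and the chain ends cis to ring B (10S); the same catalyst then cleaves the benzylic C–O bonds of the acetal, and saturated ladderane cores are known to withstand such conditions at ambient pressure.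

**Compound list**

1 | cycloocta-1,3,5,7-tetraene | C1=CC=CC=CC=C1 | starting material
2 | (Z)-1,4-dichlorobut-2-ene | ClC/C=C\CCl | starting material
3 | dipotassium cyclooctatetraenide | [K+].[K+].[CH-]1[CH-]C=CC=CC=C1 | intermediate
4 | cis-bicyclo[6.4.0]dodeca-2,4,6,10-tetraene (meso) | C1C=CC[C@H]2/C=C\C=C/C=C\[C@@H]12 | intermediate
5 | cis-anti-cis-tricyclo[6.4.0.0(2,7)]dodeca-3,5,10-triene (meso) | C1=CC[C@@H]2[C@H](C1)[C@H]1C=CC=C[C@@H]21 | intermediate
6 | tetracyclo[6.4.0.0(2,7).0(3,6)]dodeca-4,10-diene, fusions cis, neighbouring rings anti (meso) | C1=CC[C@@H]2[C@H](C1)[C@H]1[C@@H]3C=C[C@@H]3[C@@H]21 | intermediate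
7 | tetracyclo[6.4.0.0(2,7).0(3,6)]dodec-10-ene, same relative configuration (meso) | C1=CC[C@@H]2[C@H](C1)[C@H]1[C@@H]3CC[C@@H]3[C@@H]21 | intermediate
8 | bis(isopinocampheyl)(tetracyclododecan-10-yl)borane, boron on the face of H-1/H-8 | B([C@H]1C[C@H]2C[C@@H]([C@@H]1C)C2(C)C)([C@H]1C[C@H]2C[C@@H]([C@@H]1C)C2(C)C)[C@@H]1CC[C@@H]2[C@H](C1)[C@H]1[C@@H]3CC[C@@H]3[C@@H]21 | intermediate
9 | (1R,2S,3S,6R,7R,8S,10R)-tetracyclo[6.4.0.0(2,7).0(3,6)]dodecan-10-ol | O[C@@H]1CC[C@@H]2[C@H](C1)[C@H]1[C@@H]3CC[C@@H]3[C@@H]21 | intermediate
10 | (1R,2S,3S,6R,7R,8S)-tetracyclo[6.4.0.0(2,7).0(3,6)]dodecan-10-one | O=C1CC[C@@H]2[C@H](C1)[C@H]1[C@@H]3CC[C@@H]3[C@@H]21 | intermediate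
11 | cis-2-phenyl-1,3-dioxan-5-ol | O[C@@H]1CO[C@@H](OC1)c1ccccc1 | starting material
12 | 1,8-dibromooctane | BrCCCCCCCCBr | starting material
13 | sodium cis-2-phenyl-1,3-dioxan-5-olate | [Na+].[O-][C@@H]1CO[C@@H](OC1)c1ccccc1 | intermediate
14 | cis-5-(8-bromooctyloxy)-2-phenyl-1,3-dioxane | BrCCCCCCCCO[C@@H]1CO[C@@H](OC1)c1ccccc1 | intermediate
15 | [8-(cis-2-phenyl-1,3-dioxan-5-yloxy)octyl]triphenylphosphonium bromide | [Br-].c1ccccc1[P+](c1ccccc1)(c1ccccc1)CCCCCCCCO[C@@H]1CO[C@@H](OC1)c1ccccc1 | intermediate
16 | the derived triphenylphosphonium ylide | c1ccccc1P(c1ccccc1)(c1ccccc1)=CCCCCCCCO[C@@H]1CO[C@@H](OC1)c1ccccc1 | intermediate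
17 | C10-alkylidene acetal (E/Z mixture) | O(CCCCCCCC=C1CC[C@@H]2[C@H](C1)[C@H]1[C@@H]3CC[C@@H]3[C@@H]21)[C@@H]1CO[C@@H](OC1)c1ccccc1 | intermediate
18 | (10S)-saturated benzylidene acetal | O(CCCCCCCC[C@H]1CC[C@@H]2[C@H](C1)[C@H]1[C@@H]3CC[C@@H]3[C@@H]21)[C@@H]1CO[C@@H](OC1)c1ccccc1 | intermediate
19 | 2-{8-[(1R,2S,3S,6R,7R,8S,10S)-tetracyclo[6.4.0.0(2,7).0(3,6)]dodecan-10-yl]octyloxy}propane-1,3-diol | OCC(CO)OCCCCCCCC[C@H]1CC[C@@H]2[C@H](C1)[C@H]1[C@@H]3CC[C@@H]3[C@@H]21 | target

**Step count**

- Total step count: 9
- Longest linear sequence: 7 (steps 1, 2, 3, 4, 5, 8, 9)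

**Steps most likely to fail**

1. **Step 2.**
   - Risk: the monocyclic tautomer takes up the light and closes across a different diene unit, or the excited diene reopens or fragments faster than it closes. Imperfect anti folding is a lesser risk.
   - Fallback, from 4 back to 7, with nitrogen extrusion in place of the photochemical electrocyclisation: 4 is trapped through its tautomer by Diels–Alder addition of 4-phenyl-1,2,4-triazoline-3,5-dione across C3 and C6, on the face away from ring B, to give the urazole adduct F1. Diimide saturates the strained etheno bridge C4=C5 to give the dihydro urazole F2. KOH in hot 2-propanol gives the cyclic hydrazine F3, which CuCl2 followed by aqueous NH3 oxidises to the azoalkane F4. Irradiation at 350 nm expels nitrogen. The cyclohexane-1,4-diyl left behind is free to flip before it bonds and should collapse by C3–C6 bonding to the less strained anti-fused 7.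

2. **Step 1.**
   - Risk: electron transfer from the dianion to the allylic dichloride with loss of butadiene, proton abstraction by the dianion, or ring closure to the trans fusion.
   - Fallback, from 2 back to 4, building the eight-membered ring onto a preformed cis ring A: 2 and PPh3 give (Z)-but-2-ene-1,4-diylbis(triphenylphosphonium) dichloride F5. LiAlH4 reduction of commercial cis-1,2,3,6-tetrahydrophthalic anhydride gives cis-cyclohex-4-ene-1,2-dimethanol F6, and Swern oxidation gives cis-cyclohex-4-ene-1,2-dicarbaldehyde F7. LiN(SiMe3)2 converts F5 into the bis-ylide F8. Slow mixing of F8 with F7 at high dilution closes the triene ring by double Wittig olefination to 4, whose cis fusion then stems from a Diels–Alder adduct.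

3. **Step 4.**
   - Risk: sluggish hydroboration with loss of α-pinene from the reagent, and poor discrimination between the enantiotopic alkene carbons or between the two faces.
   - Fallback, from 7 back to 9, desymmetrising an epoxide instead of the alkene: mCPBA epoxidises the convex face to the meso exo-epoxide F9. Enantioselective β-elimination with lithium (S)-2-(pyrrolidin-1-ylmethyl)pyrrolidide, or its antipode, whichever removes the C12 proton, gives the allylic alcohol F10. H2 over Pd/C saturates C11=C12 to give 9.

**Further compounds**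
F1 | step 2 | N-phenylurazole Diels–Alder adduct of 5 (N–N bridge on C3/C6, anti to ring B) | C1=CC[C@@H]2[C@H](C1)[C@H]1[C@H]3C=C[C@@H]([C@@H]21)N4N3C(=O)N(c3ccccc3)C4=O
F2 | step 2 | 4,5-dihydro derivative of F1 | C1=CC[C@@H]2[C@H](C1)[C@H]1[C@H]3CC[C@@H]([C@@H]21)N4N3C(=O)N(c3ccccc3)C4=O
F3 | step 2 | bridged cyclic hydrazine | C1=CC[C@@H]2[C@H](C1)[C@H]1[C@H]3CC[C@@H]([C@@H]21)NN3
F4 | step 2 | bridged azoalkane | C1=CC[C@@H]2[C@H](C1)[C@H]1[C@H]3CC[C@@H]([C@@H]21)N=N3
F5 | step 1 | (Z)-but-2-ene-1,4-diylbis(triphenylphosphonium) dichloride | [Cl-].[Cl-].c1ccccc1[P+](c1ccccc1)(c1ccccc1)C/C=C\C[P+](c1ccccc1)(c1ccccc1)c1ccccc1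
F6 | step 1 | cis-cyclohex-4-ene-1,2-dimethanol | OC[C@H]1CC=CC[C@H]1CO
F7 | step 1 | cis-cyclohex-4-ene-1,2-dicarbaldehyde | O=C[C@H]1CC=CC[C@H]1C=O
F8 | step 1 | (Z)-but-2-ene-1,4-diylidenebis(triphenylphosphorane) | c1ccccc1P(c1ccccc1)(c1ccccc1)=C/C=C\C=P(c1ccccc1)(c1ccccc1)c1ccccc1
F9 | step 4 | meso 10,11-epoxide of 7, oxygen on the face of H-1/H-8 | O1[C@H]2C[C@@H]3[C@H]4[C@@H]5CC[C@@H]5[C@H]4[C@@H]3C[C@@H]12
F10 | step 4 | tetracyclo[6.4.0.0(2,7).0(3,6)]dodec-11-en-10-ol, OH on the face of H-1/H-8 | O[C@@H]1C=C[C@@H]2[C@H](C1)[C@H]1[C@@H]3CC[C@@H]3[C@@H]21
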